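In a one-step world, substrate would become target and the share of target among target and over-reaction product (the selectivity) would stay whole. This flask has a correction: partner attacks target, and the size of that correction is what has to be reckoned.

all flasks: substrate 0.10 M
- theta: partner 0.13 M; free catalyst 94 µM; run made earlier
- gamma: partner 0.24 M; free catalyst 94 µM; run made earlier
- zeta: partner 0.54 M; free catalyst 94 µM; run made earlier
- eta: partner 0.12 M; free catalyst 57 µM; run made earlier
- south: partner 0.500 M; free catalyst 94 µM; time 30 h
- north-west: partner 0.120 M; free catalyst 25 µM; time 30 h
- south-east: partner 0.500 M; free catalyst 25 µM; time 30 h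
- north: partner 0.120 M; free catalyst 94 µM; time 30 h

- theta (time / h: target / %, over-reaction product / %): 1.50: 15, 0; 3.00: 25, 2; 6.00: 43, 9; 12.0: 66, 12; 20.0: 74, 16
- gamma (time / h: target / %, over-reaction product / %): 4.00: 27, 9; 8.00: 42, 24; 12.0: 49, 33; 15.0: 55, 37; 20.0: 50, 45
- zeta (time / h: target / %, over-reaction product / %): 1.50: 10, 3; 3.00: 18, 11; 6.00: 22, 28; 12.0: 25, 61; 20.0: 16, 82
- eta (time / h: target / %, over-reaction product / %): 2.00: 11, 1; 5.00: 22, 5; 10.0: 40, 9; 15.0: 53, 12; 20.0: 63, 13

(standard deviation of a reading: 1.5 percentage points)

- the numbers in the tables scatter by 1.5 percentage points (one standard deviation)
- steps that have been proposed: catalyst intermediate D -> free catalyst + target; partner + free catalyst -> catalyst intermediate A; catalyst intermediate A -> catalyst intermediate B; partner -> decomposed reagent; substrate + catalyst intermediate C -> catalyst intermediate D; catalyst intermediate B -> by-product + catalyst intermediate C; partner + target -> over-reaction product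

- all flasks from highest to lowest share of target in all that became target or over-reaction product, at 30 h (south / north-west / south-east / north)
- the share of target in all that became target or over-reaction product of the flask you put first, at 30 h
- the share of target in all that became target or over-reaction product of the flask you put last, at 30 h

How large is the correction near 0.120 M of partner? Theta, the nearest run, has a share of 82.2% at its last reading. Eta, with less catalyst, has 82.9%. So north is put near theta's share, and these readings leave north against north-west open.

How large is it near 0.500 M? Zeta's two products already hold 98.0% of the substrate at its last reading, so its share is close to its target percentage. Zeta's target falls at 0.0558 h⁻¹ between its last two readings. This net fall per hour, the fade λ, is read off two scattered readings and is what remains of target's loss after target's making, so it is no rate constant of the loss; this reckoning assumes that it scales with the partner charge and stays steady. Scaled to south and run from zeta's last reading to 30 h, it leaves 9.55% target, which is this reckoning's low. South-east carries a quarter of south's catalyst, so its target is younger and it is placed above south.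

The forecast gives north > north-west > south-east > south, with top 83% (78% to 88%) and low 8.5% (5% to 13%): “South, extrapolated from zeta, gives about 8.5%.” Its low lies below the 9.55% reckoned here.

The flasks give north > north-west > south-east > south, with top 85.4% and low 9.29%.

    catalyst intermediate D → free catalyst + target (k = 0.110 s⁻¹)
    partner + free catalyst → catalyst intermediate A (k = 7.30 L mol⁻¹ s⁻¹)
    catalyst intermediate A → catalyst intermediate B (k = 0.110 s⁻¹)
    partner → decomposed reagent (k = 9.40 × 10⁻⁶ s⁻¹)
    substrate + catalyst intermediate C → catalyst intermediate D (k = 0.890 L mol⁻¹ s⁻¹)
    catalyst intermediate B → by-product + catalyst intermediate C (k = 0.190 s⁻¹)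
    partner + target → over-reaction product (k = 2.00 × 10⁻⁴ L mol⁻¹ s⁻¹)

South's 9.29% stands beside the reckoned 9.55%. South's share has moved by 5 points at 0.430 M of partner, and the forecast's range ends at 13%. A neighbour like north but charged with 0.48 M of partner (4.80 equiv) takes λ scaled to that charge, which leaves 9.74% target at 30 h. That neighbour stands at a share of 10.5%, with over-reaction product at 89.4% and 17% of its partner left.

The numbers in the tables are simulated with made-up constants; noise was put on by code.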